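The synthesis rests on forming the furanone O–C3 bond last (germacrane numbering), across a preformed ten-membered carbocycle C1–C10. The precursor is a macrocyclic 4-hydroxy-2-ynone: tertiary C10 hydroxyl, C1≡C2 alkyne, C3 ketone, with lactone, methacrylate and acetate in place. In one gold-catalysed operation water adds at C1, the C10 hydroxyl closes transannularly onto C3 and water is lost, so the 3(2H)-furanone ring (O, C10, C1, C2, C3) and the nine-membered oxacycle form together and the carbonyl moves from C3 to C1. The step exploits the 1,4-relation of O–C10 and C3 and the strain of the ring alkyne. The macrocycle comes from a bromolactone Barbier union and a Nozaki–Hiyama–Kishi closure.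

Key step: step 16

Remark on numbering: C1–C10 are the ring carbons, C11–C13 the lactone carbons, C14 the methyl on C10, C15 the acetoxymethyl carbon on C4.
Assumption: the sense of induction in the two catalyst-controlled additions (steps 2 and 7) is assigned by analogy with aryl methyl ketones and aryl aldehydes. If the first run shows the other sense, the antipodal catalyst or ligand is used and nothing else changes.

Step 1
Reactants: 1 tert-butyldimethyl(prop-2-yn-1-yloxy)silane
Product: 3 5-[(tert-butyldimethylsilyl)oxy]pent-3-yn-2-one, via lithium acetylide 2 (not isolated)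
Conditions: n-BuLi, THF, −78 °C; then MeC(O)N(OMe)Me, −78 → 0 °C; H2O
Reagents that add atoms: N-methoxy-N-methylacetamide CC(=O)N(C)OC
Why: Weinreb ketone synthesis, in which the chelated tetrahedral adduct should stop the acetylide addition at the ketone.

Step 2
Reactants: 3 5-[(tert-butyldimethylsilyl)oxy]pent-3-yn-2-one
Product: 4 (4R)-7-[(tert-butyldimethylsilyl)oxy]-4-methylhept-1-en-5-yn-4-ol
Conditions: allylB(OiPr)2, (S)-3,3'-dibromo-1,1'-bi-2-naphthol (15 mol%), PhCF3/toluene, −35 °C; aqueous work-up
Reagents that add atoms: allyldiisopropoxyborane C=CCB(OC(C)C)OC(C)C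
Why: Chiral-diol-catalysed asymmetric allylboration of a ketone, in which the closed chair transition state on the diol-bound boronate tells methyl from alkynyl and should set C10 (R).

Step 3
Reactants: 4 (4R)-7-[(tert-butyldimethylsilyl)oxy]-4-methylhept-1-en-5-yn-4-ol
Product: 6 (3R)-6-[(tert-butyldimethylsilyl)oxy]-3-hydroxy-3-methylhex-4-ynal, via ozonide 5 (not isolated)
Conditions: O3, CH2Cl2, −78 °C (indicator end point); then PPh3, −78 °C → rt
Reagents that add atoms: ozone [O-][O+]=O
Why: Ozonolysis with reductive work-up, in which the terminal alkene should react far faster than the internal alkyne and the quaternary C10 centre cannot epimerise.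

Step 4
Reactants: 7 but-2-yne-1,4-diol
Product: 8 4-hydroxybut-2-yn-1-yl acetate
Conditions: Ac2O (0.4 equiv), Et3N, DMAP (cat.), THF, 0 °C
Reagents that add atoms: acetic anhydride CC(=O)OC(C)=O
Why: Statistical mono-acylation with the diol in excess, the unreacted diol being removed by aqueous extraction.

Step 5
Reactants: 8 4-hydroxybut-2-yn-1-yl acetate
Product: 9 4-oxobut-2-yn-1-yl acetate
Conditions: Dess–Martin periodinane, CH2Cl2, 0 °C → rt
Reagents that add atoms: none
Why: Dess–Martin oxidation of a primary propargylic alcohol to the ynal, which should leave the acetate untouched.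

Step 6
Reactants: 9 4-oxobut-2-yn-1-yl acetate
Product: 10 (2Z)-2-iodo-4-oxobut-2-en-1-yl acetate
Conditions: NaI, AcOH, rt, dark
Reagents that add atoms: sodium iodide [Na+].[I-]
Why: Conjugate hydroiodination of an electron-poor alkyne by trans addition of iodide (β) and proton (α), which should place iodine cis to the formyl group and so fix the later C4=C5 geometry.

Step 7
Reactants: 10 (2Z)-2-iodo-4-oxobut-2-en-1-yl acetate
Product: 11 (2Z,4S)-4-hydroxy-2-iodohexa-2,5-dien-1-yl acetate
Conditions: (CH2=CH)2Zn, (−)-3-exo-morpholinoisoborneol (10 mol%), toluene, −30 → 0 °C; then H2O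
Reagents that add atoms: divinylzinc C=C[Zn]C=C
Why: Amino-alcohol-catalysed enantioselective 1,2-addition of an alkenylzinc to an aldehyde, in which the ligand-bound zinc chelate should select one aldehyde face and set C6.

Step 8
Reactants: 11 (2Z,4S)-4-hydroxy-2-iodohexa-2,5-dien-1-yl acetate; 12 2-(bromomethyl)prop-2-enoic acid
Product: 13 (2Z,4S)-1-acetoxy-2-iodohexa-2,5-dien-4-yl 2-(bromomethyl)prop-2-enoate
Conditions: DCC, DMAP (cat.), CH2Cl2, 0 °C
Reagents that add atoms: none
Why: Steglich esterification at low temperature, which should acylate the secondary alcohol without touching C6 or displacing the allylic bromide.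

Step 9
Reactants: 13 (2Z,4S)-1-acetoxy-2-iodohexa-2,5-dien-4-yl 2-(bromomethyl)prop-2-enoate
Product: 14 (5S)-5-[(1Z)-3-acetoxy-2-iodoprop-1-en-1-yl]-3-(bromomethyl)furan-2(5H)-one
Conditions: second-generation Grubbs catalyst RuCl2(=CHPh)(H2IMes)(PCy3) (5 mol%), CH2Cl2, 40 °C
Reagents that add atoms: none
Why: Ring-closing metathesis in which the carbene formed at the terminal vinyl group should close onto the 1,1-disubstituted acrylate to give the butenolide, the hindered iodoalkene staying inert and C6 untouched under neutral conditions.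

Step 10
Reactants: 14 (5S)-5-[(1Z)-3-acetoxy-2-iodoprop-1-en-1-yl]-3-(bromomethyl)furan-2(5H)-one; 6 (3R)-6-[(tert-butyldimethylsilyl)oxy]-3-hydroxy-3-methylhex-4-ynal
Product: 16 [(2Z)-3-[(2S,3R)-3-[(1S,3R)-6-(tert-butyldimethylsilyloxy)-1,3-dihydroxy-3-methylhex-4-yn-1-yl]-4-methylidene-5-oxooxolan-2-yl]-2-iodoprop-2-en-1-yl] acetate, via allylzinc bromide 15 (not isolated)
Conditions: Zn dust, THF/sat. aq. NH4Cl, 0 °C → rt
Reagents that add atoms: none
Why: Barbier allylation with allylic transposition, in which the aldehyde should add to C7 on the face opposite the C6 alkenyl group (trans lactone) through a Zimmerman–Traxler chair with the ring-locked γ-substituent equatorial, giving the anti C7/C8 relationship (C8 S) and the exocyclic methylene.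

Step 11
Reactants: 16 the C8 alcohol from step 10
Product: 17 (1S,3R)-1-[(2S,3R)-2-[(1Z)-3-acetoxy-2-iodoprop-1-en-1-yl]-4-methylidene-5-oxooxolan-3-yl]-6-(tert-butyldimethylsilyloxy)-3-hydroxy-3-methylhex-4-yn-1-yl 2-methylprop-2-enoate
Conditions: methacrylic anhydride, Et3N, DMAP (cat.), CH2Cl2, 0 °C
Reagents that add atoms: methacrylic anhydride C=C(C)C(=O)OC(=O)C(C)=C
Why: DMAP-catalysed acylation, which should esterify the only secondary hydroxyl (C8) with retention while the tertiary propargylic C10 hydroxyl stays free; prompt acylation at 0 °C should also forestall translactonisation to C8.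

Step 12
Reactants: 17 the C8 methacrylate silyl ether
Product: 18 the C3 primary propargylic alcohol (17 without the silyl group; 6S,7R,8S,10R)
Conditions: HF·pyridine, THF/pyridine, 0 °C → rt
Reagents that add atoms: none
Why: Fluoride-mediated cleavage of a primary silyl ether under buffered conditions that the acetate, methacrylate and methylene lactone should survive.

Step 13
Reactants: 18 the C3 primary propargylic alcohol
Product: 19 the seco-ynal (C3 aldehyde on the C1≡C2 alkyne; C4 alkenyl iodide; 6S,7R,8S,10R)
Conditions: Dess–Martin periodinane, CH2Cl2, 0 °C → rt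
Reagents that add atoms: none
Why: Dess–Martin oxidation of the primary propargylic alcohol to the ynal, to which the tertiary C10 hydroxyl is inert.

Step 14
Reactants: 19 the seco-ynal
Product: 21 (4Z,6R,7R,8S,10R)-15-acetoxy-3,10-dihydroxy-8-(methacryloyloxy)germacra-4,11(13)-dien-1-yn-12,6-olide (C3 epimers), via alkenylchromium species 20 (not isolated)
Conditions: CrCl2 (excess), NiCl2 (cat.), DMSO/THF, rt, high dilution with slow addition; then H2O
Reagents that add atoms: none
Why: Nozaki–Hiyama–Kishi reaction, in which zerovalent nickel inserts into the C4–I bond with retention of geometry, the alkenyl group passes to trivalent chromium and adds to the C3 aldehyde to close the ten-membered carbocycle; esters and the tertiary alcohol are tolerated, and the C3 configuration is irrelevant because it is oxidised next.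

Step 15
Reactants: 21 the macrocyclic C3 carbinol
Product: 22 (4Z,6R,7R,8S,10R)-15-acetoxy-10-hydroxy-8-(methacryloyloxy)-3-oxogermacra-4,11(13)-dien-1-yn-12,6-olide
Conditions: Dess–Martin periodinane, CH2Cl2, 0 °C
Reagents that add atoms: none
Why: Dess–Martin oxidation of the doubly activated (allylic and propargylic) secondary alcohol, which should give the cross-conjugated ynone from both C3 epimers.

Step 16
Reactants: 22 the macrocyclic 4-hydroxy-2-ynone
Product: 25 (4Z,6R,7R,8S,10R)-15-acetoxy-3,10-epoxy-8-(methacryloyloxy)-1-oxogermacra-2,4,11(13)-trien-12,6-olide (the target), via macrocyclic 1,3-diketone 23 (not isolated), via bicyclic hemiketal 24 (not isolated)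
Conditions: (4-CF3C6H4)3PAuCl (5 mol%), AgOSO2CF3 (5 mol%), toluene, H2O (2 equiv), rt
Reagents that add atoms: water O
Why: The carbophilic gold cation activates the strained C1≡C2 bond and water adds at C1, the β-carbon of the ynone, to give hydroxy-1,3-diketone 23; the C10 hydroxyl then attacks the C3 carbonyl across the ring to hemiketal 24, and loss of water (the former C3 carbonyl oxygen) gives the vinylogous ester. The closest known reaction type is the gold-catalysed cycloisomerisation of 4-hydroxy-2-ynones to 3(2H)-furanones, run here transannularly. The O–C3 bond closes the furanone ring by 5-exo-trig hemiketalisation and, with the same bond, the nine-membered oxacycle (O, C3 to C10), turning the carbocycle into the 11-oxabicyclo[6.2.1]undecane core. No new stereocentre is formed: C3 ends sp2 and C6, C7, C8 and C10 are untouched. The step needs hydration at C1 and not C2 (secured by the polarisation from the C3 ketone), attack by the C10 hydroxyl alone (C8 is already acylated), and tolerance of the methylene lactone, methacrylate and allylic acetate (the soft catalyst should prefer the strained alkyne, whose strain relief drives the sequence).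

Compound list
1 | tert-butyldimethyl(prop-2-yn-1-yloxy)silane | C#CCO[Si](C)(C)C(C)(C)C | starting material
2 | lithium acetylide of 1 | [Li]C#CCO[Si](C)(C)C(C)(C)C | intermediate
3 | 5-[(tert-butyldimethylsilyl)oxy]pent-3-yn-2-one | CC(=O)C#CCO[Si](C)(C)C(C)(C)C | intermediate
4 | (4R)-7-[(tert-butyldimethylsilyl)oxy]-4-methylhept-1-en-5-yn-4-ol | C=CC[C@@](C)(O)C#CCO[Si](C)(C)C(C)(C)C | intermediate
5 | ozonide (1,2,4-trioxolane) of 4 | C1OC(C[C@@](C)(O)C#CCO[Si](C)(C)C(C)(C)C)OO1 | intermediate
6 | (3R)-6-[(tert-butyldimethylsilyl)oxy]-3-hydroxy-3-methylhex-4-ynal | O=CC[C@@](C)(O)C#CCO[Si](C)(C)C(C)(C)C | intermediate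
7 | but-2-yne-1,4-diol | OCC#CCO | starting material
8 | 4-hydroxybut-2-yn-1-yl acetate | CC(=O)OCC#CCO | intermediate
9 | 4-oxobut-2-yn-1-yl acetate | CC(=O)OCC#CC=O | intermediate
10 | (2Z)-2-iodo-4-oxobut-2-en-1-yl acetate | O=C/C=C(\I)COC(C)=O | intermediate
11 | (2Z,4S)-4-hydroxy-2-iodohexa-2,5-dien-1-yl acetate | C=C[C@H](O)/C=C(\I)COC(C)=O | intermediate
12 | 2-(bromomethyl)prop-2-enoic acid | C=C(CBr)C(=O)O | starting material
13 | (2Z,4S)-1-acetoxy-2-iodohexa-2,5-dien-4-yl 2-(bromomethyl)prop-2-enoate | C=C[C@H](OC(=O)C(=C)CBr)/C=C(\I)COC(C)=O | intermediate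
14 | (5S)-5-[(1Z)-3-acetoxy-2-iodoprop-1-en-1-yl]-3-(bromomethyl)furan-2(5H)-one | O=C1O[C@H](/C=C(\I)COC(C)=O)C=C1CBr | intermediate
15 | allylzinc bromide from 14 | O=C1O[C@H](/C=C(\I)COC(C)=O)C=C1C[Zn]Br | intermediate
16 | Barbier adduct, C8 alcohol (6S,7R,8S,10R) | C=C1C(=O)O[C@H](/C=C(\I)COC(C)=O)[C@H]1[C@@H](O)C[C@@](C)(O)C#CCO[Si](C)(C)C(C)(C)C | intermediate
17 | C8 methacrylate of 16 | C=C1C(=O)O[C@H](/C=C(\I)COC(C)=O)[C@H]1[C@@H](OC(=O)C(C)=C)C[C@@](C)(O)C#CCO[Si](C)(C)C(C)(C)C | intermediate
18 | C3 primary propargylic alcohol (desilylated 17) | C=C1C(=O)O[C@H](/C=C(\I)COC(C)=O)[C@H]1[C@@H](OC(=O)C(C)=C)C[C@@](C)(O)C#CCO | intermediate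
19 | seco-ynal (C3 aldehyde, C4 iodide) | C=C1C(=O)O[C@H](/C=C(\I)COC(C)=O)[C@H]1[C@@H](OC(=O)C(C)=C)C[C@@](C)(O)C#CC=O | intermediate
20 | alkenylchromium dichloride from 19 | C=C1C(=O)O[C@H](/C=C(\[Cr](Cl)Cl)COC(C)=O)[C@H]1[C@@H](OC(=O)C(C)=C)C[C@@](C)(O)C#CC=O | intermediate
21 | (4Z,6R,7R,8S,10R)-15-acetoxy-3,10-dihydroxy-8-(methacryloyloxy)germacra-4,11(13)-dien-1-yn-12,6-olide (C3 epimers) | C=C(C)C(=O)O[C@H]1C[C@@](C)(O)C#CC(O)/C(COC(C)=O)=C\[C@H]2OC(=O)C(=C)[C@H]12 | intermediate
22 | (4Z,6R,7R,8S,10R)-15-acetoxy-10-hydroxy-8-(methacryloyloxy)-3-oxogermacra-4,11(13)-dien-1-yn-12,6-olide | C=C(C)C(=O)O[C@H]1C[C@@](C)(O)C#CC(=O)/C(COC(C)=O)=C\[C@H]2OC(=O)C(=C)[C@H]12 | intermediate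
23 | macrocyclic 10-hydroxy-1,3-diketone | C=C(C)C(=O)O[C@H]1C[C@@](C)(O)C(=O)CC(=O)/C(COC(C)=O)=C\[C@H]2OC(=O)C(=C)[C@H]12 | intermediate
24 | bicyclic 3,10-epoxy-3-hydroxy hemiketal (C3 epimers) | C=C(C)C(=O)O[C@H]1C[C@@]2(C)OC(O)(CC2=O)/C(COC(C)=O)=C\[C@H]2OC(=O)C(=C)[C@H]12 | intermediate
25 | (4Z,6R,7R,8S,10R)-15-acetoxy-3,10-epoxy-8-(methacryloyloxy)-1-oxogermacra-2,4,11(13)-trien-12,6-olide | C=C(C)C(=O)O[C@H]1C[C@@]2(C)OC(=CC2=O)/C(COC(C)=O)=C\[C@H]2OC(=O)C(=C)[C@H]12 | target

Total step count: 16. Longest linear sequence: 13 steps (7 → 25, steps 4–16).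

Steps most likely to fail

Step 14 (ring closure). Oligomerisation may outrun closure of the strained ten-membered enyne ring, and the alkenylmetal may lose the neighbouring allylic acetate by β-elimination or the nickel may insert into it. The fallback closes the ring by carbonylation and sets out from bromolactone 14. The aldehyde partner would be changed to (3R)-3-hydroxy-3-methylpent-4-ynal F2, made from but-3-yn-2-one by the allylboration of step 2 (giving (3R)-3-methylhex-5-en-1-yn-3-ol F1) and ozonolysis as in step 3. Barbier coupling of 14 with F2 (Zn, THF/aq. NH4Cl) would give the terminal-alkyne adduct F3, and methacrylic anhydride/DMAP its C8 methacrylate F4. An intramolecular carbonylative Sonogashira coupling (Pd(PPh3)2Cl2, CuI, CO 1 atm, Et3N, THF, high dilution) would then insert carbon monoxide as C3 between C4 and the alkyne terminus C2. It comes back to the route at macrocyclic ynone 22 and needs neither the ynal nor step 15.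

Step 16 (key step). The tertiary propargylic alcohol may ionise or rearrange in the Meyer–Schuster sense, or the strained cross-conjugated ynone may decompose, before water adds at C1. The fallback delivers the C1 oxygen from the C10 hydroxyl through a temporary carbonate tether and sets out from 22. CO2 (1 atm) with AgOAc (cat.) and DBU (cat.) in toluene would give, by 5-exo-dig carboxylative cyclisation, the alkylidene cyclic carbonate F8. Mild aqueous acid (pyridinium p-toluenesulfonate, wet MeCN) would hydrolyse the enol carbonate with loss of CO2 to the hydroxy-1,3-diketone, which closes and dehydrates as in the main route. It comes back at target 25.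

Step 9 (butenolide metathesis). The allylic bromide may deactivate the ruthenium carbene and the 1,1-disubstituted acrylate may engage too slowly, so that dimerisation at the terminal vinyl group takes over. The fallback installs C13 after ring closure and sets out from dienol 11. Acryloyl chloride/Et3N would give (2Z,4S)-1-acetoxy-2-iodohexa-2,5-dien-4-yl prop-2-enoate F5, and ring-closing metathesis of this unhindered acrylate the butenolide (5S)-5-[(1Z)-3-acetoxy-2-iodoprop-1-en-1-yl]furan-2(5H)-one F6. Morita–Baylis–Hillman hydroxymethylation (aq. CH2O, imidazole, THF/H2O) would give the 3-(hydroxymethyl)butenolide F7, and PBr3 (Et2O, 0 °C) converts it to the bromide. It comes back at bromolactone 14.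

Further compounds
F1 | step 14 | (3R)-3-methylhex-5-en-1-yn-3-ol | C=CC[C@@](C)(O)C#C
F2 | step 14 | (3R)-3-hydroxy-3-methylpent-4-ynal | O=CC[C@@](C)(O)C#C
F3 | step 14 | Barbier adduct with terminal alkyne, C8 alcohol (6S,7R,8S,10R) | C=C1C(=O)O[C@H](/C=C(\I)COC(C)=O)[C@H]1[C@@H](O)C[C@@](C)(O)C#C
F4 | step 14 | C8 methacrylate of F3 | C=C1C(=O)O[C@H](/C=C(\I)COC(C)=O)[C@H]1[C@@H](OC(=O)C(C)=C)C[C@@](C)(O)C#C
F5 | step 9 | (2Z,4S)-1-acetoxy-2-iodohexa-2,5-dien-4-yl prop-2-enoate | C=C[C@H](OC(=O)C=C)/C=C(\I)COC(C)=O
F6 | step 9 | (5S)-5-[(1Z)-3-acetoxy-2-iodoprop-1-en-1-yl]furan-2(5H)-one | O=C1O[C@H](/C=C(\I)COC(C)=O)C=C1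
F7 | step 9 | (5S)-5-[(1Z)-3-acetoxy-2-iodoprop-1-en-1-yl]-3-(hydroxymethyl)furan-2(5H)-one | O=C1O[C@H](/C=C(\I)COC(C)=O)C=C1CO
F8 | step 16 | macrocyclic alkylidene cyclic carbonate (C10–O–C(=O)–O–C1, C1=C2 exocyclic to the carbonate) | C=C(C)C(=O)O[C@H]1C[C@@]2(C)OC(=O)O/C2=C\C(=O)/C(COC(C)=O)=C\[C@H]2OC(=O)C(=C)[C@H]12
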